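The reading comes at 10 s, and what to watch up to then is where the reagent stands in its two phases.

    reagent in the reaction phase ⇌ reagent in the second phase, rate k1*([reagent in the reaction phase] - [reagent in the second phase]/K1) per volume of the first phase (K1 = 2.3, k1 = 0.58 s⁻¹)
    starting material + reagent in the reaction phase → target (k2 = 87 M⁻¹ s⁻¹)
    reagent in the reaction phase + target → over-reacted product (k3 = 30 M⁻¹ s⁻¹)
    starting material ⇌ dormant form (K4 = 0.98, k4 = 0.040 s⁻¹)

starting material 1.0 mM; reagent in the second phase 1.00 mM; time 10 s; volume of the second phase over the first 1.0

- in the second phase: reagent in the second phase; everything else is in the first
- charges count per volume of the first phase; a concentration in a rate is the amount of a species over the volume of its own phase; every rate counts per litre of the first phase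
- run time (flask): 10 s

- amount of target at 10 s, in percent of the starting material charged
- the change that raises the amount of target at 10 s, in percent of the starting material charged most ("none" if none brings more than 2 percentage points) (Tuesday's / Saturday's / none)
- amount of target at 10 s, in percent of the starting material charged, after Tuesday's

Two chemists disagree about this flask. The first calls the crossing the rate-limiting step: reagent in the reaction phase is eaten as it arrives, so target follows the drain of the second phase at 0.252 s⁻¹, 92.0% of the charge has crossed by the reading, and Saturday's is the obvious change. The second says the reagent soon sits at its partition value, 0.303 mM, so that starting material meets a pseudo-first-order constant of 0.0264 s⁻¹.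

Powers of ten tell them apart. The two phases approach partition at 0.832 s⁻¹, while starting material, as charged, uses up reagent in the reaction phase at 0.0870 s⁻¹. The base-ten logarithm of that ratio is 0.981, and this is the crossing margin: the powers of ten by which crossing outruns use. Crossing here is ten times faster than use, so I side with the second chemist.

My reckoning allows a lag of 1.20 s, then lets target grow at that constant on the starting material left at mid-run, thinned also by the drain into the dormant form. This gives 16.6%, and 29.2% after Tuesday's. In this reckoning Saturday's halves the lag, so my pick is Tuesday's.

The forecast takes the second side too: “the rate is limited by reagent concentration rather than transfer”. It gives 14.6% (13.5% to 15.8%), lower than my figure, names Tuesday's, and gives 26.5% (24.5% to 28%) after it.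

The simulation gives 14.7%, and 26.0% after Tuesday's. The pick is Tuesday's, worth 11 percentage points against 1.2 points for Saturday's.

The first chemist keeps this flask's opening: at 1.00 s, [reagent in the reaction phase] is 0.165 mM, below partition, with target at 0.800%. The neighbour flask charged with 1.7 mM of starting material has a margin of 0.750 and gives 13.6%, with [reagent in the reaction phase] at 0.210 mM at 10.0 s, against 0.243 mM in this flask. This flask has not come to rest at the reading. At 100 s target reaches 40.4% and starting material has fallen from 60% at the reading to 21.9%, which puts the margin, reckoned on that starting material, at 1.64. The dormant form goes from 25.0% at the reading to 24.1% at 100 s, while reagent in the second phase is down to 22.9% of its charge.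

All constants are made up; what happens was integrated by code.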